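The route rests on the C12–C13 disconnection (halimane numbering) of the side chain: C13, the methyl-bearing stereocentre, lies β to the ester carbonyl C15, so C12–C13 is the bond of a conjugate addition. A copper-catalysed enantioselective 1,4-addition of the primary Grignard carbon C12 of the bicyclic fragment (C11–C12 tether on quaternary C9 of ring B of the Δ1(10)-octalin) to the (E)-crotonate of acetonide-protected glycerol joins the two halves, sets C13 (R) and delivers the whole skeleton with the glyceryl ester in place. The precursors are the bromoethyl-octalin, built by conjugate addition–methylation and Robinson-type annulation, and (S)-solketal crotonate.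

Key step: step 11

Remark: halimane numbering is used throughout (bicyclic core C1–C10 with C1=C10, ring A = C1–C5/C10, ring B = C5–C10, side chain C11–C16, C17 on C8, C20 on C9). The target is read as (5S,8R,9R,13R) with an (R)-2,3-dihydroxypropyl ester, so H5, C17 and the C11 chain lie on one face of ring B and C20 on the other.

Step 1
Reactants: 1 allyl 2-oxocyclohexane-1-carboxylate; 2 benzyl 2-bromoethyl ether
Product: 3 allyl 1-[2-(benzyloxy)ethyl]-2-oxocyclohexane-1-carboxylate (racemic)
Conditions: K2CO3, NaI (cat.), acetone, reflux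
Reagents that add atoms: none
Why: C-alkylation of a cyclic β-keto ester enolate with a primary bromide (in situ iodide exchange); the quaternary centre formed is racemic and is destroyed in step 2.

Step 2
Reactants: 3 allyl 1-[2-(benzyloxy)ethyl]-2-oxocyclohexane-1-carboxylate
Product: 4 2-[2-(benzyloxy)ethyl]cyclohex-2-en-1-one
Conditions: Pd(OAc)2 (5 mol%), 1,2-bis(diphenylphosphino)ethane (5 mol%), MeCN, reflux
Reagents that add atoms: none
Why: Tsuji decarboxylation–dehydrogenation: zerovalent palladium formed in situ adds to the allyl ester, CO2 is lost, and β-hydride elimination from the ring CH2 of the palladium enolate should give the endocyclic 2-substituted enone with release of propene.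

Step 3
Reactants: 4 2-[2-(benzyloxy)ethyl]cyclohex-2-en-1-one
Product: 6 (2R,3R)-2-[2-(benzyloxy)ethyl]-2,3-dimethylcyclohexan-1-one, via dimethylaluminium enolate 5 (not isolated)
Conditions: Me3Al, copper thiophene-2-carboxylate (cat.), BINOL-derived bis(1-phenylethyl)amine phosphoramidite (cat.), Et2O, −30 °C; then MeLi, MeI, DMPU, THF, −30 → 0 °C
Reagents that add atoms: trimethylaluminium C[Al](C)C; iodomethane CI
Why: Copper-catalysed enantioselective conjugate addition of Me3Al to the α-substituted enone sets C8 by ligand control (ligand antipode chosen for Re-face delivery at the β-carbon, giving 3R), and the regiodefined enolate 5, activated as its ate complex by MeLi, should be methylated anti to the adjacent pseudoaxial methyl group, so that C20 enters trans to C17 and the benzyloxyethyl chain ends cis to it (2R).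

Step 4
Reactants: 6 (2R,3R)-2-[2-(benzyloxy)ethyl]-2,3-dimethylcyclohexan-1-one
Product: 7 ({(5R,6R)-6-[2-(benzyloxy)ethyl]-5,6-dimethylcyclohex-1-en-1-yl}oxy)trimethylsilane
Conditions: LiN(iPr)2, THF, −78 °C; Me3SiCl
Reagents that add atoms: chlorotrimethylsilane C[Si](C)(C)Cl
Why: Enolate silylation; the ketone has α-hydrogens only on the CH2 side (C5 of the target), so a single regioisomeric silyl enol ether should form and no stereocentre is touched.

Step 5
Reactants: 7 ({(5R,6R)-6-[2-(benzyloxy)ethyl]-5,6-dimethylcyclohex-1-en-1-yl}oxy)trimethylsilane; 8 4-methylpent-3-en-2-one (mesityl oxide)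
Product: 9 (2R,3R,6S)-2-[2-(benzyloxy)ethyl]-2,3-dimethyl-6-(2-methyl-4-oxopentan-2-yl)cyclohexan-1-one
Conditions: TiCl4, CH2Cl2, −78 °C; H2O
Reagents that add atoms: none
Why: Mukaiyama–Michael reaction: the silyl enol ether attacks the β,β-dimethyl carbon of TiCl4-activated mesityl oxide, forming C5–C4 and the quaternary C4; the C5 epimer expected alongside is carried on, because C5 is equilibrated in step 6.

Step 6
Reactants: 9 (2R,3R,6S)-2-[2-(benzyloxy)ethyl]-2,3-dimethyl-6-(2-methyl-4-oxopentan-2-yl)cyclohexan-1-one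
Product: 11 (4aS,7R,8R)-8-[2-(benzyloxy)ethyl]-4,4,7,8-tetramethyl-4,4a,5,6,7,8-hexahydronaphthalen-2(3H)-one, via ketol 10 (not isolated)
Conditions: KOH, EtOH, 60 °C; then KOtBu, tBuOH, rt (equilibration)
Reagents that add atoms: none
Why: Intramolecular aldol condensation (Robinson-type closure of ring A) of the methyl-ketone enolate onto the ring carbonyl C10 and E1cB dehydration give the C1=C10 enone; C5 (α to the ketone before, γ to the enone after closure) equilibrates under base and should settle, by a modest margin of about one gauche interaction, in the epimer whose ring B chair keeps the C4 branch and C17 equatorial, that is H5 cis to the C11 chain (4aS), the minor epimer being separable and recyclable by re-exposure to base.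

Step 7
Reactants: 11 (4aS,7R,8R)-8-[2-(benzyloxy)ethyl]-4,4,7,8-tetramethyl-4,4a,5,6,7,8-hexahydronaphthalen-2(3H)-one
Product: 12 (1R,2R,4aS)-1-[2-(benzyloxy)ethyl]-1,2,5,5-tetramethyl-1,2,3,4,4a,5,6,7-octahydronaphthalene
Conditions: LiAlH4, AlCl3, Et2O, 0 °C → reflux
Reagents that add atoms: none
Why: Mixed-hydride deoxygenation of an enone: the allylic aluminate ionises to the C2–C1–C10 allyl cation and hydride should be delivered to the secondary terminus C2, not to C10 (tertiary, flanked by quaternary C9), so C1=C10 stays in place as in the conversion of steroidal 4-en-3-ones into 4-enes, and the benzyl ether should tolerate the ether-complexed chloroalanes.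

Step 8
Reactants: 12 (1R,2R,4aS)-1-[2-(benzyloxy)ethyl]-1,2,5,5-tetramethyl-1,2,3,4,4a,5,6,7-octahydronaphthalene
Product: 13 2-[(1R,2R,4aS)-1,2,5,5-tetramethyl-1,2,3,4,4a,5,6,7-octahydronaphthalen-1-yl]ethan-1-ol
Conditions: Li, NH3(l), THF, −78 °C; NH4Cl
Reagents that add atoms: none
Why: Dissolving-metal (Birch-type) cleavage of the benzylic C–O bond; the isolated trisubstituted alkene is not reduced under these conditions.

Step 9
Reactants: 13 2-[(1R,2R,4aS)-1,2,5,5-tetramethyl-1,2,3,4,4a,5,6,7-octahydronaphthalen-1-yl]ethan-1-ol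
Product: 14 (1R,2R,4aS)-1-(2-bromoethyl)-1,2,5,5-tetramethyl-1,2,3,4,4a,5,6,7-octahydronaphthalene
Conditions: CBr4, PPh3, CH2Cl2, 0 °C
Reagents that add atoms: tetrabromomethane BrC(Br)(Br)Br
Why: Appel bromination of a primary alcohol by SN2 displacement of the oxyphosphonium group; neutral conditions leave C1=C10 untouched.

Step 10
Reactants: 15 (S)-solketal, [(4S)-2,2-dimethyl-1,3-dioxolan-4-yl]methanol; 16 (E)-but-2-enoic anhydride (crotonic anhydride)
Product: 17 [(4R)-2,2-dimethyl-1,3-dioxolan-4-yl]methyl (2E)-but-2-enoate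
Conditions: Et3N, 4-(dimethylamino)pyridine (cat.), CH2Cl2, 0 °C → rt
Reagents that add atoms: none
Why: Nucleophile-catalysed acylation of the primary alcohol; the anhydride avoids a ketene pathway, so the (E)-conjugated double bond is kept and the dioxolane stereocentre is untouched (the descriptor changes from S to R only through the priority rules).

Step 11
Reactants: 14 (1R,2R,4aS)-1-(2-bromoethyl)-1,2,5,5-tetramethyl-1,2,3,4,4a,5,6,7-octahydronaphthalene; 17 [(4R)-2,2-dimethyl-1,3-dioxolan-4-yl]methyl (2E)-but-2-enoate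
Product: 20 [(4R)-2,2-dimethyl-1,3-dioxolan-4-yl]methyl (3R)-3-methyl-5-[(1R,2R,4aS)-1,2,5,5-tetramethyl-1,2,3,4,4a,5,6,7-octahydronaphthalen-1-yl]pentanoate, via Grignard reagent 18 (not isolated), via magnesium ester enolate 19 (not isolated)
Conditions: Mg, Et2O, reflux; then 17 (1.5 equiv), CuBr·SMe2 (5 mol%), Josiphos-type ferrocenyl diphosphine (6 mol%), tBuOMe, −75 °C, slow addition of 18; aq. NH4Cl
Reagents that add atoms: none
Why: Transmetalation of Grignard reagent 18 to the diphosphine-bound copper bromide gives a chiral alkylcopper species that π-complexes the s-cis (E)-crotonate 17, adds oxidatively at C13 (σ-bound trivalent copper intermediate) and reductively eliminates to forge C12–C13, leaving magnesium enolate 19, which is protonated at C14 on work-up. The closest known reaction type is the copper/ferrocenyl-diphosphine-catalysed enantioselective conjugate addition of primary alkyl Grignard reagents to (E)-α,β-unsaturated esters. No ring is closed. The one new stereocentre, C13, is set by the ligand on copper (catalyst control): the antipode is chosen that delivers C12 to the Si face of C13, giving 13R, and the distant stereocentres C5, C8, C9 and the dioxolane carbon should neither match nor mismatch. The step needs 1,4- over 1,2-selectivity, secured by the ester acceptor, copper catalysis, low temperature and slow addition of 18, and enantiofacial selectivity, secured by the defined (E)-geometry of 17 and the ligand. The C1=C10 alkene and the acetonide are inert, and quaternary C9 sits two atoms away from the nucleophilic carbon, so it should not retard the addition.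

Step 12
Reactants: 20 [(4R)-2,2-dimethyl-1,3-dioxolan-4-yl]methyl (3R)-3-methyl-5-[(1R,2R,4aS)-1,2,5,5-tetramethyl-1,2,3,4,4a,5,6,7-octahydronaphthalen-1-yl]pentanoate
Product: 21 (2R)-2,3-dihydroxypropyl (3R)-3-methyl-5-[(1R,2R,4aS)-1,2,5,5-tetramethyl-1,2,3,4,4a,5,6,7-octahydronaphthalen-1-yl]pentanoate (target)
Conditions: AcOH/H2O (4:1), 40 °C
Reagents that add atoms: none
Why: Mild acid hydrolysis of the isopropylidene acetal; weak acid and low temperature should avoid acyl migration to the secondary hydroxyl and isomerisation of C1=C10, and no stereocentre is touched.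

Compound list
1 | allyl 2-oxocyclohexane-1-carboxylate | C=CCOC(=O)C1CCCCC1=O | starting material
2 | benzyl 2-bromoethyl ether | BrCCOCc1ccccc1 | starting material
3 | allyl 1-[2-(benzyloxy)ethyl]-2-oxocyclohexane-1-carboxylate (racemic) | C=CCOC(=O)C1(CCOCc2ccccc2)CCCCC1=O | intermediate
4 | 2-[2-(benzyloxy)ethyl]cyclohex-2-en-1-one | O=C1CCCC=C1CCOCc1ccccc1 | intermediate
5 | ({(3R)-2-[2-(benzyloxy)ethyl]-3-methylcyclohex-1-en-1-yl}oxy)dimethylalumane (aluminium enolate) | C[Al](C)OC1=C(CCOCc2ccccc2)[C@H](C)CCC1 | intermediate (not isolated)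
6 | (2R,3R)-2-[2-(benzyloxy)ethyl]-2,3-dimethylcyclohexan-1-one | c1ccccc1COCC[C@@]1(C)C(=O)CCC[C@H]1C | intermediate
7 | ({(5R,6R)-6-[2-(benzyloxy)ethyl]-5,6-dimethylcyclohex-1-en-1-yl}oxy)trimethylsilane | c1ccccc1COCC[C@@]1(C)C(O[Si](C)(C)C)=CCC[C@H]1C | intermediate
8 | 4-methylpent-3-en-2-one (mesityl oxide) | CC(=O)C=C(C)C | starting material
9 | (2R,3R,6S)-2-[2-(benzyloxy)ethyl]-2,3-dimethyl-6-(2-methyl-4-oxopentan-2-yl)cyclohexan-1-one | c1ccccc1COCC[C@@]1(C)C(=O)[C@H](C(C)(C)CC(C)=O)CC[C@H]1C | intermediate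
10 | (4aS,7R,8R)-8-[2-(benzyloxy)ethyl]-8a-hydroxy-4,4,7,8-tetramethyl-3,4,4a,5,6,7,8,8a-octahydronaphthalen-2(1H)-one (ketol, configuration at C8a open) | c1ccccc1COCC[C@@]1(C)C2(O)CC(=O)CC(C)(C)[C@@H]2CC[C@H]1C | intermediate (not isolated)
11 | (4aS,7R,8R)-8-[2-(benzyloxy)ethyl]-4,4,7,8-tetramethyl-4,4a,5,6,7,8-hexahydronaphthalen-2(3H)-one | c1ccccc1COCC[C@@]1(C)C2=CC(=O)CC(C)(C)[C@@H]2CC[C@H]1C | intermediate
12 | (1R,2R,4aS)-1-[2-(benzyloxy)ethyl]-1,2,5,5-tetramethyl-1,2,3,4,4a,5,6,7-octahydronaphthalene | c1ccccc1COCC[C@@]1(C)C2=CCCC(C)(C)[C@@H]2CC[C@H]1C | intermediate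
13 | 2-[(1R,2R,4aS)-1,2,5,5-tetramethyl-1,2,3,4,4a,5,6,7-octahydronaphthalen-1-yl]ethan-1-ol | OCC[C@@]1(C)C2=CCCC(C)(C)[C@@H]2CC[C@H]1C | intermediate
14 | (1R,2R,4aS)-1-(2-bromoethyl)-1,2,5,5-tetramethyl-1,2,3,4,4a,5,6,7-octahydronaphthalene | BrCC[C@@]1(C)C2=CCCC(C)(C)[C@@H]2CC[C@H]1C | intermediate
15 | (S)-solketal, [(4S)-2,2-dimethyl-1,3-dioxolan-4-yl]methanol | OC[C@H]1COC(C)(C)O1 | starting material
16 | (E)-but-2-enoic anhydride | C/C=C/C(=O)OC(=O)/C=C/C | starting material
17 | [(4R)-2,2-dimethyl-1,3-dioxolan-4-yl]methyl (2E)-but-2-enoate | C/C=C/C(=O)OC[C@H]1COC(C)(C)O1 | intermediate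
18 | bromo{2-[(1R,2R,4aS)-1,2,5,5-tetramethyl-1,2,3,4,4a,5,6,7-octahydronaphthalen-1-yl]ethyl}magnesium | Br[Mg]CC[C@@]1(C)C2=CCCC(C)(C)[C@@H]2CC[C@H]1C | intermediate (not isolated)
19 | bromomagnesium (Z)-enolate of ester 20 | C[C@H](CC[C@@]1(C)C2=CCCC(C)(C)[C@@H]2CC[C@H]1C)/C=C(\O[Mg]Br)OC[C@H]1COC(C)(C)O1 | intermediate (not isolated)
20 | [(4R)-2,2-dimethyl-1,3-dioxolan-4-yl]methyl (3R)-3-methyl-5-[(1R,2R,4aS)-1,2,5,5-tetramethyl-1,2,3,4,4a,5,6,7-octahydronaphthalen-1-yl]pentanoate | C[C@H](CC[C@@]1(C)C2=CCCC(C)(C)[C@@H]2CC[C@H]1C)CC(=O)OC[C@H]1COC(C)(C)O1 | intermediate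
21 | (2R)-2,3-dihydroxypropyl (3R)-3-methyl-5-[(1R,2R,4aS)-1,2,5,5-tetramethyl-1,2,3,4,4a,5,6,7-octahydronaphthalen-1-yl]pentanoate | C[C@H](CC[C@@]1(C)C2=CCCC(C)(C)[C@@H]2CC[C@H]1C)CC(=O)OC[C@H](O)CO | target

Total step count: 12. Longest linear sequence: 11 steps (steps 1–9, 11 and 12); step 10 is a one-step side branch.

Steps most likely to fail

1. Step 11 (key step). What may go wrong: erosion of enantiofacial discrimination at the small, methyl-substituted β-carbon (the dioxolane oxygens may bind magnesium and perturb the catalyst), and uncatalysed 1,2-addition of the Grignard reagent to the ester. Fallback (auxiliary control in place of catalyst control): it sets out from bromide 14. Grignard reagent 18 is added with CuBr·SMe2 (THF, −78 → −20 °C; aq. NH4Cl) to (4R)-3-[(2E)-but-2-enoyl]-4-phenyl-1,3-oxazolidin-2-one F1, which is made from commercial (R)-4-phenyl-1,3-oxazolidin-2-one, n-BuLi and (E)-but-2-enoyl chloride. In the magnesium-chelated syn-s-cis imide the phenyl group shields one face, so attack should occur on the Si face of C13 and give (4R)-3-{(3R)-3-methyl-5-[(1R,2R,4aS)-1,2,5,5-tetramethyl-1,2,3,4,4a,5,6,7-octahydronaphthalen-1-yl]pentanoyl}-4-phenyl-1,3-oxazolidin-2-one F2. The lithium alkoxide of (S)-solketal 15 (n-BuLi, THF, 0 °C) then takes over the acyl group and the route is rejoined at acetonide ester 20.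

2. Step 6. What may go wrong: the thermodynamic bias at C5 is small, epimerisation of the hindered methine may be slow, and retro-Michael loss of the mesityl oxide unit may compete with ring closure. Fallback (kinetic, hydroxyl-directed hydrogen delivery in place of equilibration): it sets out from enone 11, used as its C5 epimer mixture. Dehydrogenation with chloranil (tBuOH, reflux) erases C5 and should give the linear dienone (7R,8R)-8-[2-(benzyloxy)ethyl]-4,4,7,8-tetramethyl-4,6,7,8-tetrahydronaphthalen-2(3H)-one F3. BCl3 (CH2Cl2, −78 °C) frees the primary alcohol to give (7R,8R)-8-(2-hydroxyethyl)-4,4,7,8-tetramethyl-4,6,7,8-tetrahydronaphthalen-2(3H)-one F4. Hydrogenation with [Ir(cod)(PCy3)(py)]PF6 (H2, CH2Cl2, 0 °C), directed by the C12 hydroxyl on the C11 chain, should add hydrogen to C5=C6 from the face of that chain and give (4aS,7R,8R)-8-(2-hydroxyethyl)-4,4,7,8-tetramethyl-4,4a,5,6,7,8-hexahydronaphthalen-2(3H)-one F5 with H5 cis to C11; over-reduction of C1=C10 is the residual risk. LiAlH4/AlCl3 deoxygenation as in step 7 then rejoins the route at alcohol 13.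

3. Step 5. What may go wrong: steric retardation of bond formation between the ring carbon and the fully substituted β-carbon of mesityl oxide, with desilylation of 7 back to ketone 6 or 1,2-addition taking over. Fallback (conjugate allylation of an alkylidene ketone in place of the Michael addition): it sets out from ketone 6. Aldol addition of its lithium enolate to acetone (LiN(iPr)2, THF, −78 °C) gives (2R,3R)-2-[2-(benzyloxy)ethyl]-6-(2-hydroxypropan-2-yl)-2,3-dimethylcyclohexan-1-one F6. Acid-catalysed dehydration (TsOH, benzene, reflux) gives (2R,3R)-2-[2-(benzyloxy)ethyl]-2,3-dimethyl-6-(propan-2-ylidene)cyclohexan-1-one F7. Hosomi–Sakurai allylation (allyltrimethylsilane, TiCl4, CH2Cl2, −78 °C) places the allyl group on the dimethyl-bearing carbon to give (2R,3R,6S)-2-[2-(benzyloxy)ethyl]-2,3-dimethyl-6-(2-methylpent-4-en-2-yl)cyclohexan-1-one F8. Wacker–Tsuji oxidation of the terminal alkene (PdCl2, CuCl, O2, DMF/H2O) rejoins the route at diketone 9.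

Further compounds
F1 | step 11 | (4R)-3-[(2E)-but-2-enoyl]-4-phenyl-1,3-oxazolidin-2-one | C/C=C/C(=O)N1[C@H](c2ccccc2)COC1=O
F2 | step 11 | (4R)-3-{(3R)-3-methyl-5-[(1R,2R,4aS)-1,2,5,5-tetramethyl-1,2,3,4,4a,5,6,7-octahydronaphthalen-1-yl]pentanoyl}-4-phenyl-1,3-oxazolidin-2-one | C[C@H](CC[C@@]1(C)C2=CCCC(C)(C)[C@@H]2CC[C@H]1C)CC(=O)N1[C@H](c2ccccc2)COC1=O
F3 | step 6 | (7R,8R)-8-[2-(benzyloxy)ethyl]-4,4,7,8-tetramethyl-4,6,7,8-tetrahydronaphthalen-2(3H)-one | c1ccccc1COCC[C@@]1(C)C2=CC(=O)CC(C)(C)C2=CC[C@H]1C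
F4 | step 6 | (7R,8R)-8-(2-hydroxyethyl)-4,4,7,8-tetramethyl-4,6,7,8-tetrahydronaphthalen-2(3H)-one | OCC[C@@]1(C)C2=CC(=O)CC(C)(C)C2=CC[C@H]1C
F5 | step 6 | (4aS,7R,8R)-8-(2-hydroxyethyl)-4,4,7,8-tetramethyl-4,4a,5,6,7,8-hexahydronaphthalen-2(3H)-one | OCC[C@@]1(C)C2=CC(=O)CC(C)(C)[C@@H]2CC[C@H]1C
F6 | step 5 | (2R,3R)-2-[2-(benzyloxy)ethyl]-6-(2-hydroxypropan-2-yl)-2,3-dimethylcyclohexan-1-one (configuration at C6 open) | c1ccccc1COCC[C@@]1(C)C(=O)C(C(C)(C)O)CC[C@H]1C
F7 | step 5 | (2R,3R)-2-[2-(benzyloxy)ethyl]-2,3-dimethyl-6-(propan-2-ylidene)cyclohexan-1-one | c1ccccc1COCC[C@@]1(C)C(=O)C(=C(C)C)CC[C@H]1C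
F8 | step 5 | (2R,3R,6S)-2-[2-(benzyloxy)ethyl]-2,3-dimethyl-6-(2-methylpent-4-en-2-yl)cyclohexan-1-one | c1ccccc1COCC[C@@]1(C)C(=O)[C@H](C(C)(C)CC=C)CC[C@H]1C
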